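**Assumption:** the target's single stereocentre is (S) (read from the SMILES); commercial (S)-(−)-citronellal (≥97% ee) supplies it, and pent-4-enal, 3-bromofuran, 4-bromofuran-2-carbaldehyde and methylmalonic acid are bought.

## Retrosynthetic overview
1. Target 18 ⇒ aldehyde 15 + methylmalonic acid (Knoevenagel–Doebner; the (E)-acrylic acid is added last).
2. 15 ⇒ primary iodide 12 + 4-bromofuran-2-carbaldehyde (Negishi sp3–sp2; ring A is bought).
3. 12 ⇒ C=C cleavage, reduction and iodination of the prenyl end of 8; 8 ⇒ allylfuran 5 + 3-bromofuran (B-alkyl Suzuki; ring C is bought).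
4. Key step: ring B of 5 ⇒ 1,4-keto-aldehyde 4 ⇒ acyl-anion (Breslow) addition of (S)-citronellal to 2-allylacrolein 2; citronellal C1 becomes C2 of ring B and its C3 is the target stereocentre.
5. Ring order: only ring B is constructed (Paal–Knorr, step 2); ring C is attached in step 3 and ring A in step 6.

## Route

Step 1
Reactants: 1 pent-4-enal
Product: 2 2-methylidenepent-4-enal
Conditions: 37% aq. HCHO (1.1 equiv), pyrrolidine (10 mol%), EtCO2H (10 mol%), i-PrOH, 45 °C; distil, store cold over BHT
Reagents that add atoms: formaldehyde, C=O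
Why: Organocatalytic Mannich-type α-methylenation (enamine of 1 adds to the formaldehyde iminium, then amine elimination) converts an unbranched aldehyde into the 2-substituted acrolein.

Step 2
Reactants: 3 (3S)-3,7-dimethyloct-6-enal [(S)-citronellal]; 2 2-methylidenepent-4-enal
Product: 5 2-[(2S)-2,6-dimethylhept-5-en-1-yl]-4-(prop-2-en-1-yl)furan, via keto-aldehyde 4 (not isolated)
Conditions: 3-benzyl-5-(2-hydroxyethyl)-4-methylthiazolium chloride (15 mol%), Et3N (30 mol%), 1,4-dioxane, 70 °C, 2 (1.3 equiv) added over 6 h; then p-TsOH·H2O (40 mol%), 4 Å MS, 50 °C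
Reagents that add atoms: none
Why: Proposed new method: the thiazol-2-ylidene converts the unhindered saturated CHO of 3 into a Breslow intermediate (acyl anion equivalent) that adds irreversibly to the unsubstituted CH2 terminus of enal 2 (kept dilute by slow addition; its hindered, conjugated CHO binds the carbene only reversibly, and acyloin formation is reversible), giving 1,4-keto-aldehyde 4 in which the former aldehyde carbon of citronellal and the enal β-carbon, both electrophilic by nature, are joined, and catalytic acid then closes ring B by Paal–Knorr cyclodehydration; the closest known reaction type is the thiazolium-catalysed intermolecular Stetter reaction of aliphatic aldehydes with vinyl ketones or acrylates run one-pot with Paal–Knorr furan formation, and the stereocentre (β to the carbonyl, not enolisable) is carried over unchanged from 3.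

Step 3
Reactants: 5 2-[(2S)-2,6-dimethylhept-5-en-1-yl]-4-(prop-2-en-1-yl)furan; 6 3-bromofuran
Product: 8 2-[(2S)-2,6-dimethylhept-5-en-1-yl]-4-[3-(furan-3-yl)propyl]furan, via B-alkyl-9-BBN borane 7 (not isolated)
Conditions: 9-BBN (1.2 equiv), THF, 0 °C→rt; then 6, PdCl2(dppf) (5 mol%), 3 M aq. NaOH, THF, 65 °C
Reagents that add atoms: none
Why: 9-BBN hydroborates only the terminal monosubstituted alkene (anti-Markovnikov; the trisubstituted alkene and the furan are inert at rt), and the primary alkylborane undergoes B-alkyl Suzuki–Miyaura coupling with 3-bromofuran.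

Step 4
Reactants: 8 2-[(2S)-2,6-dimethylhept-5-en-1-yl]-4-[3-(furan-3-yl)propyl]furan
Product: 11 (4S)-5-{4-[3-(furan-3-yl)propyl]furan-2-yl}-4-methylpentan-1-ol, via diol 9 (not isolated), via aldehyde 10 (not isolated)
Conditions: OsO4 (2 mol%), NaIO4 (4 equiv), 2,6-lutidine, dioxane/H2O 3:1, rt; extractive work-up and concentration; then NaBH4, MeOH, 0 °C
Reagents that add atoms: osmium tetroxide, O=[Os](=O)(=O)=O (catalytic; its oxygen is replenished by sodium periodate, [Na+].[O-]I(=O)(=O)=O)
Why: Lemieux–Johnson oxidation, in which the only remaining C=C bond is dihydroxylated much faster than the aromatic furans and the glycol is cleaved by periodate, followed by borohydride reduction of the crude aldehyde; the stereocentre is remote and untouched.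

Step 5
Reactants: 11 (4S)-5-{4-[3-(furan-3-yl)propyl]furan-2-yl}-4-methylpentan-1-ol
Product: 12 4-[3-(furan-3-yl)propyl]-2-[(2S)-5-iodo-2-methylpentyl]furan
Conditions: PPh3, imidazole, I2, CH2Cl2, 0 °C→rt
Reagents that add atoms: iodine, II
Why: Appel iodination converts the primary alcohol to the iodide under buffered, non-acidic conditions that alkylfurans tolerate.

Step 6
Reactants: 12 4-[3-(furan-3-yl)propyl]-2-[(2S)-5-iodo-2-methylpentyl]furan; 13 4-bromofuran-2-carbaldehyde
Product: 15 4-[(4S)-5-{4-[3-(furan-3-yl)propyl]furan-2-yl}-4-methylpentyl]furan-2-carbaldehyde, via alkylzinc iodide 14 (not isolated)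
Conditions: Zn dust (TMSCl/BrCH2CH2Br-activated), LiCl, THF, 40 °C; then 13, Pd(OAc)2 (2 mol%), SPhos (4 mol%), THF, rt
Reagents that add atoms: none
Why: Zinc inserts into the primary C–I bond to give an alkylzinc iodide mild enough to spare the aldehyde, and Pd/SPhos-catalysed Negishi coupling joins it to C4 of the bromofuraldehyde.

Step 7
Reactants: 15 4-[(4S)-5-{4-[3-(furan-3-yl)propyl]furan-2-yl}-4-methylpentyl]furan-2-carbaldehyde; 16 methylmalonic acid
Product: 18 (2E)-3-{4-[(4S)-5-{4-[3-(furan-3-yl)propyl]furan-2-yl}-4-methylpentyl]furan-2-yl}-2-methylprop-2-enoic acid (CNP0088458.1), via aldol adduct 17 (not isolated)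
Conditions: 16 (3 equiv), pyridine, piperidine (20 mol%), 95 °C; cold dilute citric acid work-up
Reagents that add atoms: none
Why: Knoevenagel–Doebner condensation, in which the adduct of the furaldehyde and methylmalonic acid loses water and CO2 to give the thermodynamically preferred (E)-acid (furyl trans to CO2H) under basic conditions harmless to the alkylfurans.

## Compound list
1 | pent-4-enal | C=CCCC=O | starting material
2 | 2-methylidenepent-4-enal (2-allylacrolein) | C=CCC(=C)C=O | intermediate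
3 | (3S)-3,7-dimethyloct-6-enal, (S)-citronellal | CC(C)=CCC[C@H](C)CC=O | starting material
4 | (6S)-6,10-dimethyl-4-oxo-2-(prop-2-en-1-yl)undec-9-enal (C2 epimers) | CC(C)=CCC[C@H](C)CC(=O)CC(CC=C)C=O | intermediate
5 | 2-[(2S)-2,6-dimethylhept-5-en-1-yl]-4-(prop-2-en-1-yl)furan | CC(C)=CCC[C@H](C)Cc1cc(CC=C)co1 | intermediate
6 | 3-bromofuran | Brc1ccoc1 | starting material
7 | 9-(3-{5-[(2S)-2,6-dimethylhept-5-en-1-yl]furan-3-yl}propyl)-9-borabicyclo[3.3.1]nonane | CC(C)=CCC[C@H](C)Cc1cc(CCCB2C3CCCC2CCC3)co1 | intermediate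
8 | 2-[(2S)-2,6-dimethylhept-5-en-1-yl]-4-[3-(furan-3-yl)propyl]furan | CC(C)=CCC[C@H](C)Cc1cc(CCCc2ccoc2)co1 | intermediate
9 | (6S)-7-{4-[3-(furan-3-yl)propyl]furan-2-yl}-2,6-dimethylheptane-2,3-diol (C3 epimers) | CC(C)(O)C(O)CC[C@H](C)Cc1cc(CCCc2ccoc2)co1 | intermediate
10 | (4S)-5-{4-[3-(furan-3-yl)propyl]furan-2-yl}-4-methylpentanal | O=CCC[C@H](C)Cc1cc(CCCc2ccoc2)co1 | intermediate
11 | (4S)-5-{4-[3-(furan-3-yl)propyl]furan-2-yl}-4-methylpentan-1-ol | OCCC[C@H](C)Cc1cc(CCCc2ccoc2)co1 | intermediate
12 | 4-[3-(furan-3-yl)propyl]-2-[(2S)-5-iodo-2-methylpentyl]furan | ICCC[C@H](C)Cc1cc(CCCc2ccoc2)co1 | intermediate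
13 | 4-bromofuran-2-carbaldehyde | O=Cc1cc(Br)co1 | starting material
14 | [(4S)-5-{4-[3-(furan-3-yl)propyl]furan-2-yl}-4-methylpentyl](iodo)zinc | I[Zn]CCC[C@H](C)Cc1cc(CCCc2ccoc2)co1 | intermediate
15 | 4-[(4S)-5-{4-[3-(furan-3-yl)propyl]furan-2-yl}-4-methylpentyl]furan-2-carbaldehyde | O=Cc1cc(CCC[C@H](C)Cc2cc(CCCc3ccoc3)co2)co1 | intermediate
16 | methylmalonic acid (2-methylpropanedioic acid) | CC(C(=O)O)C(=O)O | starting material
17 | 2-[hydroxy(4-{(4S)-5-[4-(3-(furan-3-yl)propyl)furan-2-yl]-4-methylpentyl}furan-2-yl)methyl]-2-methylpropanedioic acid | CC(C(O)c1cc(CCC[C@H](C)Cc2cc(CCCc3ccoc3)co2)co1)(C(=O)O)C(=O)O | intermediate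
18 | (2E)-3-{4-[(4S)-5-{4-[3-(furan-3-yl)propyl]furan-2-yl}-4-methylpentyl]furan-2-yl}-2-methylprop-2-enoic acid | C/C(=C\c1cc(CCC[C@H](C)Cc2cc(CCCc3ccoc3)co2)co1)C(=O)O | target

## Totals and risks
Total step count: 7.
Longest linear sequence: 7 steps (1 → 2 → 5 → 8 → 11 → 12 → 15 → 18), or 6 steps counted from (S)-citronellal 3.

**Most likely to fail, 1: step 2.** The enal 2 may itself engage the carbene (acting as donor or homoenolate), its doubly allylic CH2 may isomerise under base, and citronellal may rest as its acyloin. Fallback, which replaces the catalytic acyl anion by a nitronate as a stoichiometric acyl anion equivalent: commercial (S)-citronellyl bromide (CC(C)=CCC[C@H](C)CCBr) is treated with NaNO2 in DMF to give (3S)-3,7-dimethyl-1-nitrooct-6-ene F1. The fallback then sets out from enal 2: base-catalysed Michael addition of F1 (DBU 10 mol%, MeCN, 0 °C, F1 in slight excess) gives (6S)-6,10-dimethyl-4-nitro-2-(prop-2-en-1-yl)undec-9-enal F2. A McMurry-type Nef reaction (NaOMe, then buffered aq. TiCl3/NH4OAc) converts F2 into keto-aldehyde 4, where the fallback comes back to the route; 4 is closed to furan 5 with catalytic TsOH as in step 2.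

**Most likely to fail, 2: step 4.** OsO4/periodate may also attack the two electron-rich alkylfurans. Fallback, which cleaves the C=C bond before any furan exists: setting out from 3, acetalisation (HC(OMe)3, cat. TsOH, MeOH) gives (6S)-8,8-dimethoxy-2,6-dimethyloct-2-ene F3. Ozonolysis with NaBH4 work-up gives (4S)-6,6-dimethoxy-4-methylhexan-1-ol F4, and mild aqueous acid (PPTS, acetone/H2O) releases (3S)-6-hydroxy-3-methylhexanal F5. F5 serves as the donor with 2 under the step 2 conditions and gives, through (6S)-9-hydroxy-6-methyl-4-oxo-2-(prop-2-en-1-yl)nonanal F6, the furan (4S)-4-methyl-5-[4-(prop-2-en-1-yl)furan-2-yl]pentan-1-ol F7. Hydroboration with 2.2 equiv 9-BBN takes up the free OH as a borinate, forming 9-{3-[5-((2S)-5-(9-borabicyclo[3.3.1]nonan-9-yloxy)-2-methylpentyl)furan-3-yl]propyl}-9-borabicyclo[3.3.1]nonane F8. Suzuki coupling of F8 with 6 as in step 3, with basic work-up to hydrolyse the B–O bond, comes back to the route at alcohol 11 (skipping 5, 8, 9 and 10).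

**Most likely to fail, 3: step 6.** The alkylzinc may add to or be quenched by the free furaldehyde, and 15 may not survive the coupling cleanly. Fallback, which olefinates first so the coupling partner carries no aldehyde: setting out from 13, Wittig reaction with ethyl 2-(triphenylphosphoranylidene)propanoate (toluene, 80 °C) gives ethyl (2E)-3-(4-bromofuran-2-yl)-2-methylprop-2-enoate F9. Negishi coupling of F9 with alkylzinc iodide 14 (made from 12 as in step 6) gives ethyl (2E)-3-{4-[(4S)-5-{4-[3-(furan-3-yl)propyl]furan-2-yl}-4-methylpentyl]furan-2-yl}-2-methylprop-2-enoate F10. Saponification (LiOH, THF/MeOH/H2O, then mild acidification) comes back to the route at target 18, bypassing 15 and 17 and not using 16.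

## Further compounds
F1 | step 2 | (3S)-3,7-dimethyl-1-nitrooct-6-ene | CC(C)=CCC[C@H](C)CC[N+](=O)[O-]
F2 | step 2 | (6S)-6,10-dimethyl-4-nitro-2-(prop-2-en-1-yl)undec-9-enal | CC(C)=CCC[C@H](C)CC([N+](=O)[O-])CC(CC=C)C=O
F3 | step 4 | (6S)-8,8-dimethoxy-2,6-dimethyloct-2-ene | CC(C)=CCC[C@H](C)CC(OC)OC
F4 | step 4 | (4S)-6,6-dimethoxy-4-methylhexan-1-ol | OCCC[C@H](C)CC(OC)OC
F5 | step 4 | (3S)-6-hydroxy-3-methylhexanal | OCCC[C@H](C)CC=O
F6 | step 4 | (6S)-9-hydroxy-6-methyl-4-oxo-2-(prop-2-en-1-yl)nonanal | OCCC[C@H](C)CC(=O)CC(CC=C)C=O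
F7 | step 4 | (4S)-4-methyl-5-[4-(prop-2-en-1-yl)furan-2-yl]pentan-1-ol | OCCC[C@H](C)Cc1cc(CC=C)co1
F8 | step 4 | 9-{3-[5-((2S)-5-(9-borabicyclo[3.3.1]nonan-9-yloxy)-2-methylpentyl)furan-3-yl]propyl}-9-borabicyclo[3.3.1]nonane | B1(OCCC[C@H](C)Cc2cc(CCCB3C4CCCC3CCC4)co2)C2CCCC1CCC2
F9 | step 6 | ethyl (2E)-3-(4-bromofuran-2-yl)-2-methylprop-2-enoate | C/C(=C\c1cc(Br)co1)C(=O)OCC
F10 | step 6 | ethyl (2E)-3-{4-[(4S)-5-{4-[3-(furan-3-yl)propyl]furan-2-yl}-4-methylpentyl]furan-2-yl}-2-methylprop-2-enoate | C/C(=C\c1cc(CCC[C@H](C)Cc2cc(CCCc3ccoc3)co2)co1)C(=O)OCC
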